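Each flask holds 1.5 M of substrate, and every portion of it needs its own portion of gas, so the first amount to reckon is how long that gas takes to arrive.

    gas phase ⇌ dissolved gas, rate k1*(csat - [dissolved gas]) (k1 = 0.0411 s⁻¹, csat = 200 mM)
    substrate + dissolved gas + catalyst → catalyst + product (k2 = 13.8 M⁻² s⁻¹)
    2 substrate → homo dimer (k3 = 1.48 × 10⁻⁶ M⁻¹ s⁻¹)
    crystals ⇌ product, rate k4*(cs4 - [product]) while solid is left; crystals form when [product] > cs4 (cs4 = 0.49 M, k4 = 0.124 s⁻¹)
    catalyst + added ligand ⇌ idle complex (K5 = 0.959 M⁻¹, k5 = 0.0235 M⁻¹ s⁻¹)

| setting | winter | dawn | summer |
|---|---|---|---|
| substrate | 1.5 M | 1.5 M | 1.5 M |
| gas phase | 200 mM (held) | 200 mM (held) | 200 mM (held) |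
| catalyst | 38 mM | 38 mM | 38 mM |
| added ligand | 210 mM | 320 mM | 470 mM |
| time | 4.0 min | 4.0 min | 4.0 min |

- a species is counted by the substrate in it: one homo dimer counts as two
- amounts and yields of product count crystals too
- for a step with 2 of a species take k times the square, and two of it per event
- given per volume of solution although it is solid: crystals
- at the start none of the gas is dissolved
- run time (winter): 4.0 min

- which of these there is most of at the end, counted by the substrate in it, winter (substrate / product)
- which of these there is most of at the end, counted by the substrate in it, dawn (substrate / product)
- which of these there is most of at the end, counted by the substrate in it, summer (substrate / product)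
- amount of the one of these that there is most of at the end, in percent of the substrate charged, winter
- amount of the one of these that there is most of at the end, in percent of the substrate charged, dawn
- amount of the one of these that there is most of at the end, in percent of the substrate charged, summer

With none dissolved, gas crosses at a ceiling rate of 8.22 mM s⁻¹, the transfer coefficient times the saturation concentration, and slower as it dissolves. At that ceiling the substrate's gas takes a ceiling time of 3.04 min, less than the 4.0 min run. The path to homo dimer starts by taking substrate at 0.00666 mM s⁻¹, far below the ceiling, so we drop it. Once the added ligand has balanced, and taking it as charged, we reckon the free share of catalyst at 0.832 in winter, 0.765 at dawn and 0.689 in summer.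

Our first way replaces the falling substrate by its mean, 0.750 M. In winter dissolved gas is then taken up at 0.327 s⁻¹, in series with the transfer coefficient, and the substrate seems gone in 3.42 min.

Our second way is a ledger with no mean in it. Gas delivered either has reacted or stands dissolved, and we define the catalyst time τ as the time in which substrate falls by a factor e with gas at saturation, a pseudo-first-order time: 11.5 s in winter, 12.5 s at dawn, 13.8 s in summer. Elapsed time is then the sum of the ceiling time times the share of substrate used, the dissolved gas over the ceiling rate, and τ times the ln of charge over substrate left.

The mean's winter time is exactly the ceiling time plus twice τ, so both ways carry the same ceiling time, which makes this common part no check, and they differ in what they add to it. The mean is the one that cheats: the ln grows without bound as substrate vanishes, so in the ledger substrate is not gone at that time.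

We therefore use the ledger. Dissolved gas lies between none and saturation, so we take half, which costs 12.2 s and leaves 45.4 s for the tail. Counting the whole ceiling time gives a higher estimate of the share left, and putting that share back gives a lower estimate. Winter gets 1.91% and 1.41%, dawn 2.63% and 1.79%, summer 3.77% and 2.29%. Taking product as the rest, it outweighs substrate in each flask.

The forecast names product in each flask, at 98.5%, 97.7% and 96.6%, holding that more ligand “slows the final catalyst-dependent tail”.

The simulation gives 98.2%, 97.8% and 97.1% of product in winter, dawn and summer, with 1.77%, 2.20% and 2.83% of substrate left, each inside our pair. Winter's readings at 4.00 min, put into the ledger with its τ, sum to 4.01 min. The dawn flask with 0.023 M of catalyst has τ of 20.6 s, and the two passes give 11.0% and 4.15% left. That flask holds 6.35% of substrate and 93.6% of product at 4.00 min.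

Its constants stand for no real mixture.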